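**Retrosynthetic overview**

- Feature: number the cyclohexene C1 (quaternary; CH3 and Cα of the Cα=Cβ link to coumarin B), C2 (H and C8 of coumarin A), C3=C4(CH3), C5, C6. C1 with its neighbours C2 and C6 maps onto the quaternary carbon and the two β-carbons of a prochiral 4,4-disubstituted cyclohexa-2,5-dienone (C4 as carbonyl). Because O1 and C8 of coumarin A are ortho, an aryl ester Cα(=O)–O1 can deliver C8 to C2 through a six-membered lactone.
- Last disconnections: the pyranone ring of coumarin A (C4a–C4 and O1–C2) by ortho-formylation and Wittig lactonisation of a free phenol; Cα=Cβ by Horner–Wadsworth–Emmons olefination of a lactol with the coumarin B methylphosphonate made from citropten.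
- The lactol comes from the enone lactone of the key step: C4–CH3 through the C3 enol triflate and Negishi coupling, C5–C6 saturation with diimide, half-reduction of the lactone.
- Key disconnection C2–C8: enantioselective reductive Heck desymmetrisation of the achiral 2-bromo-3,5-dimethoxyphenyl dienone ester. This ester is made from benzoic acid by Birch methylation, esterification and a late bis-allylic oxidation; the free 4-oxo-dienoic acid is avoided because it would lose CO2 to p-cresol.
- Ring order: carbocycle (from benzoic acid), then the lactone ring in the key step (opened again at the olefination), then the pyranone ring of coumarin A last; coumarin B is carried in intact.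

Key step: step 5

Remark: the ligand antipode that gives the (6aS,10aS) product of step 5 cannot be predicted with confidence and is fixed in the first ligand screen; the CIP descriptors change from (S,S) in the lactone series to (R,R) in the styryl series only because substituent priorities change, no centre being inverted.

**Route**

Step 1
Reactants: 1 benzoic acid
Product: 3 1-methylcyclohexa-2,5-diene-1-carboxylic acid, via dilithium enediolate 2 (not isolated)
Conditions: Li, NH3(l)/THF, −78 °C; MeI, −78 °C; NH4Cl, then aq. HCl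
Reagents that add atoms: iodomethane, CI
Why: Birch reduction of the benzoate to its cross-conjugated enediolate and C-alkylation at the carboxyl-bearing carbon (Birch reductive alkylation) should give the skipped diene with the quaternary centre that later becomes C1.

Step 2
Reactants: 4 3,5-dimethoxyphenol
Product: 5 2-bromo-3,5-dimethoxyphenol
Conditions: NBS (1.0 equiv), i-Pr2NH (10 mol%), CH2Cl2, −78 → 0 °C
Reagents that add atoms: N-bromosuccinimide, O=C1CCC(=O)N1Br
Why: Electrophilic aromatic bromination in which the secondary amine turns NBS into an N-bromoamine hydrogen-bonded to the phenol, so bromine is delivered ortho to the hydroxyl group rather than between the methoxy groups (the minor 4-bromo isomer is removed by chromatography).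

Step 3
Reactants: 3 1-methylcyclohexa-2,5-diene-1-carboxylic acid; 5 2-bromo-3,5-dimethoxyphenol
Product: 7 2-bromo-3,5-dimethoxyphenyl 1-methylcyclohexa-2,5-diene-1-carboxylate, via acid chloride 6 (not isolated)
Conditions: (COCl)2, DMF (cat.), CH2Cl2, 0 °C → rt; then 5, Et3N, DMAP (cat.), CH2Cl2, 0 °C → rt
Reagents that add atoms: none
Why: Acid chloride formation followed by DMAP-catalysed acylation of the hindered phenol; the α-quaternary acid can form neither a ketene nor an epimer, and the skipped diene is stable to these non-oxidising conditions.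

Step 4
Reactants: 7 2-bromo-3,5-dimethoxyphenyl 1-methylcyclohexa-2,5-diene-1-carboxylate
Product: 8 2-bromo-3,5-dimethoxyphenyl 1-methyl-4-oxocyclohexa-2,5-diene-1-carboxylate
Conditions: (C5H5NH)2Cr2O7, t-BuOOH, Celite, benzene, 10 °C → rt
Reagents that add atoms: tert-butyl hydroperoxide, CC(C)(C)OO
Why: Chromium-mediated bis-allylic C–H oxidation with tert-butyl hydroperoxide as terminal oxidant should convert the skipped diene into the cross-conjugated dienone; the ketone is introduced only after esterification because the free 4-oxo acid would decarboxylate, and the quaternary C1 blocks aromatisation.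

Step 5
Reactants: 8 2-bromo-3,5-dimethoxyphenyl 1-methyl-4-oxocyclohexa-2,5-diene-1-carboxylate
Product: 9 (6aS,10aS)-1,3-dimethoxy-6a-methyl-10,10a-dihydro-6H-benzo[c]chromene-6,9(6aH)-dione
Conditions: Pd2(dba)3 (2.5 mol%), BINAP (6 mol%, the enantiomer required for 9), HCO2H/i-Pr2NEt (syringe pump), DMF, 80 °C
Reagents that add atoms: none
Why: Zerovalent palladium inserts into the hindered C–Br bond, the arylpalladium bromide adds syn across one of the two enantiotopic enone C=C bonds (6-exo-trig, closing the six-membered lactone once the ester has rotated into its s-trans form), and the palladium enolate so formed cannot undergo β-hydride elimination (C1 is quaternary, H on C2 is anti to palladium) and is reduced by formate with loss of CO2. The closest known reaction is the palladium-catalysed enantioselective reductive Heck desymmetrisation of cyclohexa-2,5-dienones carrying an aryl halide on an ether or amine tether at the quaternary carbon, and palladium-mediated ring closures through aryl ester tethers are established in biaryl lactone synthesis. C10a (C2 of the cyclohexene) is set by the chiral ligand, which decides which alkene inserts; C6a (C1) becomes stereogenic in the same event and is held cis to C10a by the three-atom ester tether and the syn insertion. The step needs alkene insertion to outrun formate reduction of the arylpalladium intermediate, which slow addition of the formate and the doubly activated dienone should secure. It also needs the aryl ester to survive, which the aprotic medium and the neopentyl-like acyl carbon should secure.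

Step 6
Reactants: 9 (6aS,10aS)-1,3-dimethoxy-6a-methyl-10,10a-dihydro-6H-benzo[c]chromene-6,9(6aH)-dione
Product: 11 (6aS,10aS)-1,3-dimethoxy-6a-methyl-6-oxo-6a,10a-dihydro-6H-benzo[c]chromen-9-yl trifluoromethanesulfonate, via potassium dienolate 10 (not isolated)
Conditions: KN(SiMe3)2, THF, −78 °C; PhNTf2, −78 → 0 °C
Reagents that add atoms: N-phenylbis(trifluoromethanesulfonimide), O=S(=O)(N(c1ccccc1)S(=O)(=O)C(F)(F)F)C(F)(F)F
Why: Kinetic enol triflate formation: the enone can be deprotonated only at C10 (C8 is vinylic, the γ-position C6a is quaternary), so a single cross-conjugated dienolate forms and is O-sulfonylated without touching C6a or C10a.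

Step 7
Reactants: 11 (6aS,10aS)-1,3-dimethoxy-6a-methyl-6-oxo-6a,10a-dihydro-6H-benzo[c]chromen-9-yl trifluoromethanesulfonate
Product: 12 (6aS,10aS)-1,3-dimethoxy-6a,9-dimethyl-6a,10a-dihydro-6H-benzo[c]chromen-6-one
Conditions: Me2Zn, Pd(PPh3)4 (5 mol%), THF, 0 °C → rt
Reagents that add atoms: dimethylzinc, C[Zn]C
Why: Negishi cross-coupling of the alkenyl triflate with Me2Zn tolerates the aryl lactone and is run at or below room temperature so that the cyclohexadiene does not undergo 1,5-hydrogen shifts.

Step 8
Reactants: 12 (6aS,10aS)-1,3-dimethoxy-6a,9-dimethyl-6a,10a-dihydro-6H-benzo[c]chromen-6-one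
Product: 13 (6aS,10aS)-1,3-dimethoxy-6a,9-dimethyl-6a,7,8,10a-tetrahydro-6H-benzo[c]chromen-6-one
Conditions: 2-O2NC6H4SO2NHNH2, Et3N, CH2Cl2, rt
Reagents that add atoms: none
Why: Diimide reduction (concerted syn transfer of H2 from HN=NH made in situ) should prefer the cis-disubstituted C7=C8 bond of the diene over the trisubstituted C9=C10 bond and leave lactone and arene untouched; no stereocentre is formed or affected.

Step 9
Reactants: 13 (6aS,10aS)-1,3-dimethoxy-6a,9-dimethyl-6a,7,8,10a-tetrahydro-6H-benzo[c]chromen-6-one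
Product: 14 (6aS,10aS)-1,3-dimethoxy-6a,9-dimethyl-6a,7,8,10a-tetrahydro-6H-benzo[c]chromen-6-ol (lactol; both C6 epimers)
Conditions: i-Bu2AlH (1.1 equiv), CH2Cl2, −78 °C; aq. potassium sodium tartrate
Reagents that add atoms: none
Why: Half-reduction of a lactone with i-Bu2AlH at −78 °C: the tetrahedral aluminium hemiacetal of the hindered carbonyl should persist until hydrolysis, giving the 2-hydroxychroman, and neither ring stereocentre is enolisable.

Step 10
Reactants: 15 5,7-dimethoxy-2H-chromen-2-one (citropten)
Product: 17 5,7-dimethoxy-2-oxo-2H-chromene-8-carbaldehyde, via aryl iminium chloride 16 (not isolated)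
Conditions: POCl3, DMF, 0 → 70 °C; aq. NaOAc
Reagents that add atoms: N,N-dimethylformamide, CN(C)C=O; water, O
Why: Vilsmeier–Haack formylation: of the two positions activated by both methoxy groups, C8 (flanked by one methoxy group and the ring oxygen, para to the 5-methoxy group) is more accessible than C6 (between two methoxy groups), and the pyranone ring is deactivated.

Step 11
Reactants: 17 5,7-dimethoxy-2-oxo-2H-chromene-8-carbaldehyde
Product: 18 8-(hydroxymethyl)-5,7-dimethoxy-2H-chromen-2-one
Conditions: NaBH4, MeOH/THF, 0 °C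
Reagents that add atoms: none
Why: Chemoselective hydride reduction of the aryl aldehyde by NaBH4 at 0 °C, under which the coumarin lactone and its C3=C4 bond should not be attacked.

Step 12
Reactants: 18 8-(hydroxymethyl)-5,7-dimethoxy-2H-chromen-2-one
Product: 20 diethyl [(5,7-dimethoxy-2-oxo-2H-chromen-8-yl)methyl]phosphonate, via benzylic bromide 19 (not isolated)
Conditions: PBr3, CH2Cl2, 0 °C; then P(OEt)3, 120 °C
Reagents that add atoms: triethyl phosphite, CCOP(OCC)OCC
Why: Bromination of the benzylic alcohol with PBr3 followed by Michaelis–Arbuzov reaction of the reactive benzylic bromide with triethyl phosphite.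

Step 13
Reactants: 14 (6aS,10aS)-1,3-dimethoxy-6a,9-dimethyl-6a,7,8,10a-tetrahydro-6H-benzo[c]chromen-6-ol; 20 diethyl [(5,7-dimethoxy-2-oxo-2H-chromen-8-yl)methyl]phosphonate
Product: 23 8-[(E)-2-[(1R,2R)-2-(2-hydroxy-4,6-dimethoxyphenyl)-1,4-dimethylcyclohex-3-en-1-yl]ethenyl]-5,7-dimethoxy-2H-chromen-2-one, via phosphonate carbanion 21 (not isolated), via ring-opened aldehyde 22 (not isolated)
Conditions: 20 (1.6 equiv), KN(SiMe3)2 (2.7 equiv), THF, −78 → 0 °C; then 14, 0 → 45 °C; aq. NH4Cl
Reagents that add atoms: none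
Why: Horner–Wadsworth–Emmons olefination: the lactolate opens to the phenoxide aldehyde, whose α-quaternary carbonyl cannot enolise or epimerise, and the benzylic phosphonate carbanion should give the (E)-alkene; work-up is kept near neutral because the ortho-cyclohexenylphenol can cyclise under acid.

Step 14
Reactants: 23 8-[(E)-2-[(1R,2R)-2-(2-hydroxy-4,6-dimethoxyphenyl)-1,4-dimethylcyclohex-3-en-1-yl]ethenyl]-5,7-dimethoxy-2H-chromen-2-one
Product: 25 8-[(E)-2-[(1R,2R)-2-(3-formyl-2-hydroxy-4,6-dimethoxyphenyl)-1,4-dimethylcyclohex-3-en-1-yl]ethenyl]-5,7-dimethoxy-2H-chromen-2-one, via salicyl alcohol 24 (not isolated)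
Conditions: MgCl2, Et3N, (CH2O)n, MeCN, reflux; aq. NH4Cl
Reagents that add atoms: formaldehyde (as paraformaldehyde), C=O
Why: Casnati–Skattebøl ortho-formylation: the magnesium-bound phenol oxygen delivers formaldehyde to the only free ortho carbon (the future C4a of coumarin A) and the hydroxymethyl group is oxidised in situ by hydride transfer to a second formaldehyde, so the position between the two methoxy groups is not attacked.

Step 15
Reactants: 25 8-[(E)-2-[(1R,2R)-2-(3-formyl-2-hydroxy-4,6-dimethoxyphenyl)-1,4-dimethylcyclohex-3-en-1-yl]ethenyl]-5,7-dimethoxy-2H-chromen-2-one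
Product: 27 8-[(E)-2-[(1R,2R)-2-(5,7-dimethoxy-2-oxo-2H-chromen-8-yl)-1,4-dimethylcyclohex-3-en-1-yl]ethenyl]-5,7-dimethoxy-2H-chromen-2-one (CNP0164660.2), via ortho-hydroxycinnamate 26 (not isolated)
Conditions: Ph3P=CHCO2Et, PhNEt2, 200 °C
Reagents that add atoms: ethyl (triphenylphosphoranylidene)acetate, CCOC(=O)C=P(c1ccccc1)(c1ccccc1)c1ccccc1
Why: Wittig olefination of the salicylaldehyde with the stabilised ylide should give the (E)-ortho-hydroxycinnamate, which at this temperature isomerises and lactonises with loss of ethanol (the classical coumarin synthesis), completing coumarin A without touching the stereocentres.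

**Compound list**

1 | benzoic acid | O=C(O)c1ccccc1 | starting material
2 | dilithium enediolate of 1,4-dihydrobenzoic acid | [Li+].[Li+].[O-]C([O-])=C1C=CCC=C1 | intermediate (not isolated)
3 | 1-methylcyclohexa-2,5-diene-1-carboxylic acid | CC1(C(=O)O)C=CCC=C1 | intermediate
4 | 3,5-dimethoxyphenol | COc1cc(O)cc(OC)c1 | starting material
5 | 2-bromo-3,5-dimethoxyphenol | COc1cc(O)c(Br)c(OC)c1 | intermediate
6 | 1-methylcyclohexa-2,5-diene-1-carbonyl chloride | CC1(C(=O)Cl)C=CCC=C1 | intermediate (not isolated)
7 | 2-bromo-3,5-dimethoxyphenyl 1-methylcyclohexa-2,5-diene-1-carboxylate | CC1(C(=O)Oc2cc(OC)cc(OC)c2Br)C=CCC=C1 | intermediate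
8 | 2-bromo-3,5-dimethoxyphenyl 1-methyl-4-oxocyclohexa-2,5-diene-1-carboxylate | CC1(C(=O)Oc2cc(OC)cc(OC)c2Br)C=CC(=O)C=C1 | intermediate
9 | (6aS,10aS)-1,3-dimethoxy-6a-methyl-10,10a-dihydro-6H-benzo[c]chromene-6,9(6aH)-dione | O=C1Oc2cc(OC)cc(OC)c2[C@@H]2CC(=O)C=C[C@]12C | intermediate
10 | potassium (6aS,10aS)-1,3-dimethoxy-6a-methyl-6-oxo-6a,10a-dihydro-6H-benzo[c]chromen-9-olate | O=C1Oc2cc(OC)cc(OC)c2[C@@H]2C=C([O-])C=C[C@]12C.[K+] | intermediate (not isolated)
11 | (6aS,10aS)-1,3-dimethoxy-6a-methyl-6-oxo-6a,10a-dihydro-6H-benzo[c]chromen-9-yl trifluoromethanesulfonate | O=C1Oc2cc(OC)cc(OC)c2[C@@H]2C=C(OS(=O)(=O)C(F)(F)F)C=C[C@]12C | intermediate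
12 | (6aS,10aS)-1,3-dimethoxy-6a,9-dimethyl-6a,10a-dihydro-6H-benzo[c]chromen-6-one | O=C1Oc2cc(OC)cc(OC)c2[C@@H]2C=C(C)C=C[C@]12C | intermediate
13 | (6aS,10aS)-1,3-dimethoxy-6a,9-dimethyl-6a,7,8,10a-tetrahydro-6H-benzo[c]chromen-6-one | O=C1Oc2cc(OC)cc(OC)c2[C@@H]2C=C(C)CC[C@]12C | intermediate
14 | (6aS,10aS)-1,3-dimethoxy-6a,9-dimethyl-6a,7,8,10a-tetrahydro-6H-benzo[c]chromen-6-ol (both C6 epimers) | OC1Oc2cc(OC)cc(OC)c2[C@@H]2C=C(C)CC[C@]12C | intermediate
15 | 5,7-dimethoxy-2H-chromen-2-one (citropten) | COc1cc(OC)c2ccc(=O)oc2c1 | starting material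
16 | N-[(5,7-dimethoxy-2-oxo-2H-chromen-8-yl)methylidene]-N-methylmethanaminium chloride | COc1cc(OC)c2ccc(=O)oc2c1C=[N+](C)C.[Cl-] | intermediate (not isolated)
17 | 5,7-dimethoxy-2-oxo-2H-chromene-8-carbaldehyde | COc1cc(OC)c2ccc(=O)oc2c1C=O | intermediate
18 | 8-(hydroxymethyl)-5,7-dimethoxy-2H-chromen-2-one | COc1cc(OC)c2ccc(=O)oc2c1CO | intermediate
19 | 8-(bromomethyl)-5,7-dimethoxy-2H-chromen-2-one | COc1cc(OC)c2ccc(=O)oc2c1CBr | intermediate (not isolated)
20 | diethyl [(5,7-dimethoxy-2-oxo-2H-chromen-8-yl)methyl]phosphonate | CCOP(=O)(Cc1c(OC)cc(OC)c2ccc(=O)oc12)OCC | intermediate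
21 | potassium salt of the benzylic carbanion of 20 | CCOP(=O)([CH-]c1c(OC)cc(OC)c2ccc(=O)oc12)OCC.[K+] | intermediate (not isolated)
22 | (1S,2S)-2-(2-hydroxy-4,6-dimethoxyphenyl)-1,4-dimethylcyclohex-3-ene-1-carbaldehyde (reacts as its phenoxide) | O=C[C@@]1(C)CCC(C)=C[C@H]1c1c(O)cc(OC)cc1OC | intermediate (not isolated)
23 | 8-[(E)-2-[(1R,2R)-2-(2-hydroxy-4,6-dimethoxyphenyl)-1,4-dimethylcyclohex-3-en-1-yl]ethenyl]-5,7-dimethoxy-2H-chromen-2-one | COc1cc(OC)c2ccc(=O)oc2c1/C=C/[C@@]1(C)CCC(C)=C[C@H]1c1c(O)cc(OC)cc1OC | intermediate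
24 | 8-[(E)-2-[(1R,2R)-2-[2-hydroxy-3-(hydroxymethyl)-4,6-dimethoxyphenyl]-1,4-dimethylcyclohex-3-en-1-yl]ethenyl]-5,7-dimethoxy-2H-chromen-2-one | COc1cc(OC)c2ccc(=O)oc2c1/C=C/[C@@]1(C)CCC(C)=C[C@H]1c1c(O)c(CO)c(OC)cc1OC | intermediate (not isolated)
25 | 8-[(E)-2-[(1R,2R)-2-(3-formyl-2-hydroxy-4,6-dimethoxyphenyl)-1,4-dimethylcyclohex-3-en-1-yl]ethenyl]-5,7-dimethoxy-2H-chromen-2-one | COc1cc(OC)c2ccc(=O)oc2c1/C=C/[C@@]1(C)CCC(C)=C[C@H]1c1c(O)c(C=O)c(OC)cc1OC | intermediate
26 | ethyl (E)-3-[3-[(1R,6R)-6-[(E)-2-(5,7-dimethoxy-2-oxo-2H-chromen-8-yl)ethenyl]-3,6-dimethylcyclohex-2-en-1-yl]-2-hydroxy-4,6-dimethoxyphenyl]prop-2-enoate | COc1cc(OC)c2ccc(=O)oc2c1/C=C/[C@@]1(C)CCC(C)=C[C@H]1c1c(OC)cc(OC)c(/C=C/C(=O)OCC)c1O | intermediate (not isolated)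
27 | 8-[(E)-2-[(1R,2R)-2-(5,7-dimethoxy-2-oxo-2H-chromen-8-yl)-1,4-dimethylcyclohex-3-en-1-yl]ethenyl]-5,7-dimethoxy-2H-chromen-2-one | COc1cc(OC)c2ccc(=O)oc2c1/C=C/[C@@]1(C)CCC(C)=C[C@H]1c1c(OC)cc(OC)c2ccc(=O)oc12 | target

**Step count and risks**

Total step count: 15. Longest linear sequence: 11 steps (steps 1, 3 to 9, 13 to 15); step 2 and steps 10 to 12 are side branches.

Steps most likely to fail:

Step 5. Formate may reduce the arylpalladium bromide before the ester has turned into the s-trans rotamer needed for insertion, so bromine is lost without ring closure. The activated ester may also be cleaved by acyl transfer, or the ligand may discriminate poorly between the two alkenes. The fallback sets out from 6 and 4 and comes back at 9; it makes the same C2–C8 bond without a metal and without a reductant. Acid chloride 6 is condensed with the unbrominated phenol 4 (Et3N, DMAP) to give 3,5-dimethoxyphenyl 1-methylcyclohexa-2,5-diene-1-carboxylate F1, which is oxidised as in step 4 to 3,5-dimethoxyphenyl 1-methyl-4-oxocyclohexa-2,5-diene-1-carboxylate F2. Sc(OTf)3 (10 mol%) in (CF3)2CHOH at 0 °C → rt should then bring about an intramolecular Friedel–Crafts conjugate addition of the arene carbon ortho to the ester oxygen (para to a methoxy group) to the activated dienone. This should give racemic cis-1,3-dimethoxy-6a-methyl-10,10a-dihydro-6H-benzo[c]chromene-6,9(6aH)-dione F3, cis by the same tether argument. Preparative chromatography on a chiral stationary phase then supplies 9. The price is half of the material and the catalytic asymmetric step; the gain is that no reduction competes with ring closure.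

Step 13. The α-quaternary aldehyde, largely masked as the lactolate, may react slowly with the hindered di-ortho-substituted phosphonate carbanion, which is meanwhile consumed by conjugate addition to the C3=C4 bond of another coumarin. The fallback sets out from 14 and comes back at 23; it builds the alkene by cross-coupling instead of carbonyl olefination. Ohira–Bestmann homologation of 14 (dimethyl (1-diazo-2-oxopropyl)phosphonate, K2CO3, MeOH, rt) gives 2-[(1R,6S)-6-ethynyl-3,6-dimethylcyclohex-2-en-1-yl]-3,5-dimethoxyphenol F4. Syn-hydroboration with excess pinacolborane (Cp2Zr(H)Cl 10 mol%, Et3N, 60 °C; the phenol is O-borylated transiently and freed on work-up) gives 2-[(1R,6R)-3,6-dimethyl-6-[(E)-2-(4,4,5,5-tetramethyl-1,3,2-dioxaborolan-2-yl)ethenyl]cyclohex-2-en-1-yl]-3,5-dimethoxyphenol F5. Citropten 15 is iodinated at C8 (N-iodosuccinimide, cat. CF3CO2H, MeCN) to 8-iodo-5,7-dimethoxy-2H-chromen-2-one F6. Suzuki–Miyaura coupling of F5 with F6 (Pd(dppf)Cl2, K3PO4, dioxane/H2O, 70 °C) should give 23 with the E geometry fixed by the hydroboration.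

Step 8. Discrimination between the two C=C bonds of the diene may be incomplete (reduction of the trisubstituted bond or of both), giving isomeric or saturated lactones that are hard to separate. The fallback sets out from 11 and comes back at 13; it reduces the alkene before the methyl group is introduced, when the bond to be kept is an electron-poor triflyloxy-alkene. Homogeneous hydrogenation of 11 (H2 1 atm, RhCl(PPh3)3, benzene/EtOH, rt) should saturate only the disubstituted C7=C8 bond and give (6aS,10aS)-1,3-dimethoxy-6a-methyl-6-oxo-6a,7,8,10a-tetrahydro-6H-benzo[c]chromen-9-yl trifluoromethanesulfonate F7. The coupling of step 7 (Me2Zn, Pd(PPh3)4) applied to F7 then gives 13.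

**Further compounds**

F1 | step 5 | 3,5-dimethoxyphenyl 1-methylcyclohexa-2,5-diene-1-carboxylate | CC1(C(=O)Oc2cc(OC)cc(OC)c2)C=CCC=C1
F2 | step 5 | 3,5-dimethoxyphenyl 1-methyl-4-oxocyclohexa-2,5-diene-1-carboxylate | CC1(C(=O)Oc2cc(OC)cc(OC)c2)C=CC(=O)C=C1
F3 | step 5 | racemic cis-1,3-dimethoxy-6a-methyl-10,10a-dihydro-6H-benzo[c]chromene-6,9(6aH)-dione (racemate of 9) | O=C1Oc2cc(OC)cc(OC)c2C2CC(=O)C=CC12C
F4 | step 13 | 2-[(1R,6S)-6-ethynyl-3,6-dimethylcyclohex-2-en-1-yl]-3,5-dimethoxyphenol | C#C[C@@]1(C)CCC(C)=C[C@H]1c1c(O)cc(OC)cc1OC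
F5 | step 13 | 2-[(1R,6R)-3,6-dimethyl-6-[(E)-2-(4,4,5,5-tetramethyl-1,3,2-dioxaborolan-2-yl)ethenyl]cyclohex-2-en-1-yl]-3,5-dimethoxyphenol | CC1(C)OB(/C=C/[C@@]2(C)CCC(C)=C[C@H]2c2c(O)cc(OC)cc2OC)OC1(C)C
F6 | step 13 | 8-iodo-5,7-dimethoxy-2H-chromen-2-one | COc1cc(OC)c2ccc(=O)oc2c1I
F7 | step 8 | (6aS,10aS)-1,3-dimethoxy-6a-methyl-6-oxo-6a,7,8,10a-tetrahydro-6H-benzo[c]chromen-9-yl trifluoromethanesulfonate | O=C1Oc2cc(OC)cc(OC)c2[C@@H]2C=C(OS(=O)(=O)C(F)(F)F)CC[C@]12C
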